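**Retrosynthetic overview**
1. Rings A/C/B are the 7-methoxychromone with its 4'-methoxyphenyl group, and rings D/F/E are the 7''-hydroxychromone with its 4'''-hydroxyphenyl group. The strategy rests on C8'' of ring D, the carbon that carries ring B, which is flanked by C7''–OH on one side and C8a''–O1'' on the other.
2. Cutting ring F at C4''–C4a'' and O1''–C2'' uncovers a 2-arylresorcinol whose two hydroxyls and two free ortho CH positions are interchangeable. The other piece is an aroylacetic ester that brings C2''–C4'' and ring E, with its phenol masked as a benzyl ether.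
3. The 2-arylresorcinol is cut at the C3'–C8'' biaryl bond (Suzuki–Miyaura) into 3'-bromo-4',7-dimethoxyflavone and 2,6-bis(methoxymethoxy)phenylboronic acid. The boronic acid comes from resorcinol by directed ortho-lithiation.
4. The bromoflavone comes from paeonol and 3-bromo-4-methoxybenzaldehyde by chalcone formation and oxidative cyclisation.
5. Order of ring formation: ring C (step 2), biaryl bond (step 5), ring F (step 8). Rings A, B, D and E are bought, and debenzylation ends the route.

Key step: step 8

Assumption: the target SMILES holds no stereocentre and no axial descriptor, so the C3'–C8'' axis is treated as configurationally undefined and no control of axial chirality is attempted.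

**Step 1**
Reactants: 1 paeonol (2-hydroxy-4-methoxyacetophenone); 2 3-bromo-4-methoxybenzaldehyde
Product: 3 (E)-3-(3-bromo-4-methoxyphenyl)-1-(2-hydroxy-4-methoxyphenyl)prop-2-en-1-one
Conditions: KOH (50% aq., 5 equiv), EtOH, rt; then 1 M HCl
Reagents that add atoms: none
Why: Claisen–Schmidt condensation, in which the methyl ketone enolate of 1 adds to the non-enolisable aldehyde 2 and E1cB loss of water gives the conjugated enone in its favoured E geometry.

**Step 2**
Reactants: 3 the 2'-hydroxychalcone
Product: 5 2-(3-bromo-4-methoxyphenyl)-7-methoxychromen-4-one, via racemic flavanone 4 (not isolated)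
Conditions: I2 (10 mol %), DMSO, 130 °C
Reagents that add atoms: none
Why: Iodine-catalysed oxidative cyclisation of a 2'-hydroxychalcone, in which oxa-Michael closure to 4, alpha-iodination and loss of HI build ring C while DMSO reoxidises HI to I2; the aryl bromide and methyl ethers are inert, and the transient C2 stereocentre of 4 is erased.

**Step 3**
Reactants: 6 resorcinol
Product: 7 1,3-bis(methoxymethoxy)benzene
Conditions: NaH (2.4 equiv), MOMCl (2.4 equiv), DMF, 0 °C to rt
Reagents that add atoms: chloromethyl methyl ether, COCCl
Why: Williamson-type O-alkylation of the bis-phenoxide; the two acetals protect the phenols and act as directing groups for the next step.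

**Step 4**
Reactants: 7 1,3-bis(methoxymethoxy)benzene
Product: 10 2,6-bis(methoxymethoxy)phenylboronic acid, via aryllithium 8 (not isolated), via lithium aryltriisopropoxyborate 9 (not isolated)
Conditions: n-BuLi (1.1 equiv), THF, 0 °C to rt; B(OiPr)3 (1.5 equiv), −78 °C to rt; sat. aq. NH4Cl
Reagents that add atoms: triisopropyl borate, CC(C)OB(OC(C)C)OC(C)C (boron); water, O (the two boronic acid oxygens, on hydrolysis); n-butyllithium, [Li]CCCC (lithium of 8 and 9 only)
Why: Directed ortho-metalation, in which the C2–H between the two chelating acetal oxygens is lithiated selectively and borate trapping with near-neutral hydrolysis gives the boronic acid without loss of the acetals.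

**Step 5**
Reactants: 5 the 3'-bromoflavone; 10 2,6-bis(methoxymethoxy)phenylboronic acid (1.5–2 equiv)
Product: 11 2-{3-[2,6-bis(methoxymethoxy)phenyl]-4-methoxyphenyl}-7-methoxychromen-4-one
Conditions: Pd(OAc)2 (5 mol %), SPhos (2-dicyclohexylphosphino-2',6'-dimethoxybiphenyl, 10 mol %), K3PO4 (3 equiv), 1,4-dioxane/H2O 5:1, 90 °C
Reagents that add atoms: none
Why: Suzuki–Miyaura cross-coupling forms the C3'–C8'' bond; the bulky electron-rich biarylphosphine makes a tri-ortho-substituted biaryl accessible and lets coupling outrun protodeboronation of 10, which is used in excess.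

**Step 6**
Reactants: 11 the bis-MOM biaryl flavone
Product: 12 2-[3-(2,6-dihydroxyphenyl)-4-methoxyphenyl]-7-methoxychromen-4-one
Conditions: conc. HCl (cat.), MeOH/THF, 55 °C
Reagents that add atoms: none
Why: Acid-catalysed transacetalisation of both MOM ethers to methanol; aryl methyl ethers and the chromone tolerate dilute acid.

**Step 7**
Reactants: 13 4'-benzyloxyacetophenone
Product: 14 ethyl 3-(4-benzyloxyphenyl)-3-oxopropanoate
Conditions: NaH (2.5 equiv), (EtO)2CO (3 equiv), THF, reflux; then ice, 1 M HCl
Reagents that add atoms: diethyl carbonate, CCOC(=O)OCC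
Why: Crossed Claisen condensation of the ketone enolate with non-enolisable diethyl carbonate, driven by irreversible deprotonation of the beta-keto ester; the benzyl ether is inert to base.

**Step 8**
Reactants: 12 the symmetric 2-arylresorcinol; 14 ethyl 3-(4-benzyloxyphenyl)-3-oxopropanoate
Product: 17 2-(4-benzyloxyphenyl)-7-hydroxy-8-[2-methoxy-5-(7-methoxy-4-oxochromen-2-yl)phenyl]chromen-4-one, via aroylketene 15 (not isolated), via ortho-hydroxyaryl 1,3-diketone 16 (not isolated)
Conditions: 14 (3 equiv, in portions), no solvent, melt at 240 °C under Ar sweep (EtOH and H2O driven off), 2–3 h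
Reagents that add atoms: none
Why: Above about 200 °C keto ester 14 loses ethanol to aroylketene 15, which acylates ring D of 12 at the carbon ortho to one hydroxyl and para to the other, directly or by O-acylation and thermal acyl shift, forging C4''–C4a'' and giving diketone 16. The hydroxyl next to the new acyl group then adds to the benzyloxyphenyl ketone in a 6-exo-trig closure and the hemiketal loses water, which forms O1''–C2'' and closes pyranone ring F. This is the Mentzer pyrone synthesis, the acid-free thermal condensation of resorcinols and phloroglucinols with aroylacetic esters, known for resorcinol itself and for 2-alkylresorcinols. Site selectivity needs no control, because the local symmetry of ring D about the biaryl bond exchanges its two hydroxyls and its two free ortho carbons, so either side delivers the 8''-aryl-7''-hydroxy pattern, while the ring D carbon meta to both hydroxyls is unactivated. Chromone rather than 4-arylcoumarin formation is secured by excluding acid, so that the ester carbon (as the ketene) and not a protonated ketone is the electrophile; rings A, B and C hold no free hydroxyl and are less electron rich, and once ring F is closed the C4'' carbonyl deactivates ring D against a second annulation. No stereocentre is formed.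

**Step 9**
Reactants: 17 the 4'''-O-benzyl biflavone
Product: 18 7-hydroxy-2-(4-hydroxyphenyl)-8-[2-methoxy-5-(7-methoxy-4-oxochromen-2-yl)phenyl]chromen-4-one (CNP0121664.0)
Conditions: H2 (1 atm), Pd/C (10 wt %), THF/MeOH, rt
Reagents that add atoms: none
Why: Catalytic hydrogenolysis of a benzyl aryl ether; benzylic C–O cleavage at 1 atm should be much faster than saturation of the chromone C2=C3 bonds, and the methyl ethers are untouched.

**Compound list**
1 | paeonol, 1-(2-hydroxy-4-methoxyphenyl)ethanone | COc1ccc(C(C)=O)c(O)c1 | starting material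
2 | 3-bromo-4-methoxybenzaldehyde | COc1ccc(C=O)cc1Br | starting material
3 | (E)-3-(3-bromo-4-methoxyphenyl)-1-(2-hydroxy-4-methoxyphenyl)prop-2-en-1-one | COc1ccc(C(=O)/C=C/c2ccc(OC)c(Br)c2)c(O)c1 | intermediate
4 | rac-2-(3-bromo-4-methoxyphenyl)-7-methoxychroman-4-one (not isolated) | COc1ccc2C(=O)CC(c3ccc(OC)c(Br)c3)Oc2c1 | intermediate
5 | 2-(3-bromo-4-methoxyphenyl)-7-methoxychromen-4-one | COc1ccc2c(=O)cc(-c3ccc(OC)c(Br)c3)oc2c1 | intermediate
6 | resorcinol | Oc1cccc(O)c1 | starting material
7 | 1,3-bis(methoxymethoxy)benzene | COCOc1cccc(OCOC)c1 | intermediate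
8 | [2,6-bis(methoxymethoxy)phenyl]lithium (not isolated) | [Li]c1c(OCOC)cccc1OCOC | intermediate
9 | lithium [2,6-bis(methoxymethoxy)phenyl]triisopropoxyborate (not isolated) | [Li+].COCOc1cccc(OCOC)c1[B-](OC(C)C)(OC(C)C)OC(C)C | intermediate
10 | 2,6-bis(methoxymethoxy)phenylboronic acid | COCOc1cccc(OCOC)c1B(O)O | intermediate
11 | 2-{3-[2,6-bis(methoxymethoxy)phenyl]-4-methoxyphenyl}-7-methoxychromen-4-one | COc1ccc2c(=O)cc(-c3ccc(OC)c(-c4c(OCOC)cccc4OCOC)c3)oc2c1 | intermediate
12 | 2-[3-(2,6-dihydroxyphenyl)-4-methoxyphenyl]-7-methoxychromen-4-one | COc1ccc2c(=O)cc(-c3ccc(OC)c(-c4c(O)cccc4O)c3)oc2c1 | intermediate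
13 | 4'-benzyloxyacetophenone | CC(=O)c1ccc(OCc2ccccc2)cc1 | starting material
14 | ethyl 3-(4-benzyloxyphenyl)-3-oxopropanoate | CCOC(=O)CC(=O)c1ccc(OCc2ccccc2)cc1 | intermediate
15 | 3-(4-benzyloxyphenyl)-3-oxoprop-1-en-1-one, the aroylketene (not isolated) | O=C=CC(=O)c1ccc(OCc2ccccc2)cc1 | intermediate
16 | 1-(4-benzyloxyphenyl)-3-{2,4-dihydroxy-3-[2-methoxy-5-(7-methoxy-4-oxochromen-2-yl)phenyl]phenyl}propane-1,3-dione (not isolated) | COc1ccc2c(=O)cc(-c3ccc(OC)c(-c4c(O)ccc(C(=O)CC(=O)c5ccc(OCc6ccccc6)cc5)c4O)c3)oc2c1 | intermediate
17 | 2-(4-benzyloxyphenyl)-7-hydroxy-8-[2-methoxy-5-(7-methoxy-4-oxochromen-2-yl)phenyl]chromen-4-one | COc1ccc2c(=O)cc(-c3ccc(OC)c(-c4c(O)ccc5c(=O)cc(-c6ccc(OCc7ccccc7)cc6)oc45)c3)oc2c1 | intermediate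
18 | 7-hydroxy-2-(4-hydroxyphenyl)-8-[2-methoxy-5-(7-methoxy-4-oxochromen-2-yl)phenyl]chromen-4-one | COc1ccc2c(=O)cc(-c3ccc(OC)c(-c4c(O)ccc5c(=O)cc(-c6ccc(O)cc6)oc45)c3)oc2c1 | target

**Total step count:** 9
**Longest linear sequence:** 6 steps (1, 2, 5, 6, 8, 9, or equally 3, 4, 5, 6, 8, 9)

**Steps most likely to fail**

**Step 8.**
- C-acylation of a resorcinol-type ring, which is less activated than phloroglucinol, may be slower than self-condensation of the aroylketene.
- The melt may stay heterogeneous.
- The remaining phenol may be O-acylated.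
- Traces of acid may divert the condensation towards the coumarin manifold.

The fallback builds ring F stepwise and still uses the symmetry of ring D. It sets out from 12. C-acetylation with AcOH and BF3·OEt2 at 90 °C (Nencki-type Friedel–Crafts acylation, one isomer for the same symmetry reason) should give 2-[3-(3-acetyl-2,6-dihydroxyphenyl)-4-methoxyphenyl]-7-methoxychromen-4-one F1. The lithium polyanion of this ketone (LiN(SiMe3)2, 4.5 equiv, THF, −78 °C) is C-aroylated with 4-benzyloxybenzoyl chloride, a Baker–Venkataraman-type construction, to diketone 16, which is isolated this time. Cyclodehydration with catalytic p-TsOH in refluxing toluene brings the fallback back to the route at 17.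

**Step 5.** Protodeboronation of the 2,6-dialkoxy boronic acid in hot aqueous base may outpace transmetalation onto the hindered arylpalladium species. The fallback inverts the polarity of the coupling and sets out from 5 and from 7.
- Miyaura borylation of 5 (bis(pinacolato)diboron, PdCl2(dppf), KOAc, dioxane, 90 °C) should give 7-methoxy-2-[4-methoxy-3-(4,4,5,5-tetramethyl-1,3,2-dioxaborolan-2-yl)phenyl]chromen-4-one F2. Its boron has only one ortho substituent, so it is far less prone to protodeboronation.
- Aryllithium 8, made from 7 as in step 4, is quenched with I2 to give 2-iodo-1,3-bis(methoxymethoxy)benzene F3.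
- Coupling of the two (Pd(OAc)2, SPhos, K3PO4, dioxane/H2O, 90 °C) comes back to the route at 11.

**Step 9.** Low solubility of the biflavone may slow the hydrogenolysis, and forcing it may start to saturate the chromone C2=C3 bonds. The fallback replaces reduction by Lewis-acid heterolysis of the benzyl ether with a cation scavenger. It sets out from 17, which is treated with BCl3 (4 equiv) and pentamethylbenzene (3 equiv) in CH2Cl2 at −78 °C, then MeOH and water. This comes back to the route at 18. The methoxy groups at C7 and C4' lie next to no chelating carbonyl and should resist BCl3 at this temperature. No new compound arises on this way (F0).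

**Further compounds**
F1 | step 8 | 2-[3-(3-acetyl-2,6-dihydroxyphenyl)-4-methoxyphenyl]-7-methoxychromen-4-one | COc1ccc2c(=O)cc(-c3ccc(OC)c(-c4c(O)ccc(C(C)=O)c4O)c3)oc2c1
F2 | step 5 | 7-methoxy-2-[4-methoxy-3-(4,4,5,5-tetramethyl-1,3,2-dioxaborolan-2-yl)phenyl]chromen-4-one | COc1ccc2c(=O)cc(-c3ccc(OC)c(B4OC(C)(C)C(C)(C)O4)c3)oc2c1
F3 | step 5 | 2-iodo-1,3-bis(methoxymethoxy)benzene | COCOc1cccc(OCOC)c1I
F0 | step 9 | none | none
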